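The runs come from a simulation on assumed constants.

Late in the earlier runs D sank, in the south-west run from 14.1% to 10.1%, so the D standing in a flask was less than the D made, and the ratio of E to D at the highest D reading of a run was the nearest I could come to what that flask had made. I wanted it for one decision: should the next charge of Q go in at once, or be fed?

| setting | south-east | south-west | north-east | violet | teal | red | grey |
|---|---|---|---|---|---|---|---|
| J | 12 mM | 12 mM | 12 mM | 12 mM | 12 mM (in portions, 5, over 4.0 h) | 12 mM | 12 mM (fed, over 4.0 h) |
| Q | 15.6 mM | 7.8 mM | 31 mM | 15.6 mM (fed, over 4.0 h) | 15.6 mM | 15.6 mM | 15.6 mM |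
| remark | run made earlier | run made earlier | run made earlier | all else is in the flask from the start; the feed brings no volume worth counting | first portion at the start, last at 4.0 h | everything together at the start | all else is in the flask from the start; the feed brings no volume worth counting |
| time |  |  |  | 5.0 h | 5.0 h | 5.0 h | 5.0 h |

- south-east (time / h: D / %, E / %): 0.250: 15.6, 5.5; 0.500: 22.0, 5.5; 1.33: 27.6, 8.0; 3.00: 24.3, 7.0
- south-west (time / h: D / %, E / %): 0.333: 10.4, 2.0; 0.667: 13.9, 2.9; 1.50: 14.1, 3.4; 4.00: 10.1, 1.1
- north-east (time / h: D / %, E / %): 1.00: 42.5, 16.7; 2.00: 43.3, 20.7; 3.00: 41.9, 20.6; 4.00: 39.8, 19.3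

(each reading ± 1 percentage point)



* the flask with the highest share of D in D plus E ("all alike" if they lie within 1.5 percentage points) (violet / teal / red / grey / all alike)
* share of D in D plus E at the end, violet
* share of D in D plus E at the end, teal
* share of D in D plus E at the end, red
* share of D in D plus E at the end, grey

That ratio read 0.241 in the south-west run and 0.478 in the north-east run, rising with the charge of Q. I took the ratio at which E and D form to be cQ divided by a constant, the equal-rate level c×, the value of cQ at which E and D form equally; it is a selectivity factor that depends on cQ. For an exponential decay, the mean of cQ weighted by cQ itself is half the charge, so the two runs give c× = 49.0 mM. This is a reading, with 1 percentage point of scatter on a south-west E of only 3.4%.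

The early rise of D plus E in the south-west run read as a time constant of 0.270 h. Feeding Q over 4.0 h should therefore hold violet near 1.05 mM, below the 7.80 mM weighted mean of red. My formation shares of D were 97.9% for violet and 86.3% for red, before any fading of D; the south-east run, made like red, read 77.6% at its last reading.

The forecast also chose violet, with 88% (83% to 94%), 80% for teal, 77.5% for red and 83% for grey: “Q stays steady near 1.6 mM, share about 88%”. My violet figure stood higher. I would feed Q.

The flasks gave 93.1% for violet, 78.5% for teal, 73.8% for red and 83.8% for grey.

    J + Q → D (k = 56.0 /M/h)
    J + 2 Q → E (k = 1300 /M²/h)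
    J + D → Z (k = 24.0 /M/h)
    Q → X (k = 1.10 /h)

Violet beat the forecast by 5.1 points. Taking the turning of Q into X away cut the gap between violet and red from 19 points to 9 points, so that step carries a part of the gap. At 2.50 h, violet held 2.27 mM of Q, more than I had reckoned, and with c× that level gives a formation share of 95.6%. The neighbour flask with 3.9 mM of Q has a quarter of the feed; a level scaled to match gives 98.9%, and that flask gave 98.0%.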